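## The problem

The target is a labdane: rings A (C1–C5, C10) and B (C5–C10) form a trans-fused decalin, the C8=C9 bond is tetrasubstituted, and C9 carries a two-carbon chain (C11–C12) ending at the β-carbon C13 of a butenolide. Five stereocentres have to be set (C2, C4, C5, C6, C10). C4 and C10 are quaternary and hold their axial groups, the C19 hydroxymethyl and the C20 methyl, on the same (β) face; H5 and the equatorial hydroxyls at C2 and C6 are α. C5, C6 and C10 are contiguous, so one of them can set the other two by 1,2-induction, and the C10 methyl, once in place, closes the β face of ring A and can direct C4. C2 has no such neighbour: its equatorial oxygen is the thermodynamic arrangement, but kinetic reactions at C2 are steered by the same C20 methyl toward the axial epimer. The butenolide will not survive hydrides, enolate bases or hard organometallic reagents and must arrive at the end. The C8=C9 alkene would be the first site attacked by the oxidants needed at C4, so C4 has to be finished before that alkene exists. The feature that opens the molecule is ring B: once C8=C9 is traced back to a C9 ketone, C10, C5 and C6 are the α-, β- and γ-carbons of a cyclohexanone with the methyl on the α-carbon and the oxygen on the γ-carbon. The two bonds that leave ring B for ring A (C5–C4 and C10–C1) are then the bonds of a conjugate addition–enolate alkylation on a 4-oxygenated 2-methylcyclohex-2-enone, and the required trans,trans pattern is the normal anti,anti outcome.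

## Retrosynthesis

**C12–C13 (butenolide).** Target 27 is the tris-desilylation product of 26. Cutting C12–C13 of 26 gives alkylborane 25, made in the flask from diene 23, and 4-bromofuran-2(5H)-one 24. The neighbouring cut at C9–C11 with a ready-made butenolide chain would ask a very hindered sp2 carbon to couple with a functionalised sp3 organometallic. The chosen cut puts the sp3–sp2 coupling at an open primary carbon and brings the fragile lactone in at the second-to-last step. The forward reaction must hydroborate the vinyl group and not the tetrasubstituted alkene, and couple under a base the bromobutenolide tolerates.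

**C9–C11 and C8–C17.** Diene 23 comes from enol triflate 22 by vinylation, 22 from ketone 21, and the C8 methyl from enolate methylation of 15 to 16. Because C10 is quaternary, C8 is the only enolizable position of the C9 ketone, so both the methylation and the enol triflate are regiochemically fixed. The side chain and the alkene are thereby reduced to one carbonyl group.

**C4–C18.** The quaternary C4 of 21 is traced through alcohol 20 to aldehyde 19, which is cut at C4–C18 to give aldehyde 18. Aldehyde 18 comes from the exocyclic alkene of 16 through epoxide 17. Cutting C4–C19 instead would bring a one-carbon electrophile in from the open α face and put the oxygenated carbon equatorial, the wrong epimer. The forward reaction asks for α-face methylation under control of the C10 methyl and for enolization of the aldehyde beside the ketone, which is why C8 is methylated first.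

**C2–O (configuration only).** The 2α-silyl ether 15 comes from alcohol 14, and 14 from the 2β-alcohol 12 by inversion through ester 13. No skeleton changes. The correction is placed while C4 is still trigonal, so that the axial oxygen has one syn-axial neighbour and not two.

**C2–C3 (ring A).** Alcohol 12 opens at C2–C3 to keto aldehyde 11 by a type-2 carbonyl-ene retron. This one cut turns ring A into two arms on ring B, an acetaldehyde arm on C10 and an isopropenyl group on C5. The forward isomerisation makes the ring, the C2 oxygen and the C4 methylene handle without adding an atom. Cuts at C1–C2 or C3–C4 would need extra activating groups on ring B. Aldehyde 11 is reached from keto ester 9 through diol 10, because the ester cannot be reduced past the more reactive ketone.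

**C4–C5 and C10–C1 (key step).** Keto ester 9 is cut at both bonds to give enone 5, isopropenylmagnesium bromide 6 and ethyl bromoacetate 7, joined through enolate 8. Two skeletal bonds and two stereocentres (C5, C10) are traded for one carbinol centre and two purchased reagents. The forward reaction needs anti addition relative to the C6 silyloxy group and anti alkylation relative to the new C5 group.

**Enone 5.** Silyl ether 5 comes from (S)-alcohol 4, obtained by lipase resolution of racemate 3. Racemate 3 is the γ-oxidation product of 2-methylcyclohex-2-en-1-one 1 by way of silyl dienol ether 2. The only stereocentre is a secondary allylic carbinol, the kind of centre a lipase resolves.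

## Roads not taken

**Alternative 1:** The cut is at C5–C10 and C6–C7, so that both rings close at once. Anodic oxidation of triene A1 would turn its aryl enol ether into a radical cation, which adds across the C7=C8–C9=C10 diene to give cycloadduct A2.
- Merits: one step makes rings A and B, sets C5, C6 and C10, and leaves the C8=C9 alkene and the C11–C12 chain in place. C2 can be made with the right configuration on an open chain, so no inversion and no hindered enol triflate coupling are needed. After the ring-forming step this road is clearly shorter.
- Weak points: A1 needs an acyclic quaternary C4 stereocentre and a geometrically defined tetrasubstituted diene whose inner methyl opposes the s-cis conformation. The new C5–C10 bond joins a carbon next to a quaternary centre to a fully substituted diene terminus. Facial control rests on the remote C2 and C4 centres through a flexible tether. The aryl ether at C6 must later be removed oxidatively.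
- Comparison: the chosen plan is longer after its key step. It sets against this a cheap cyclic precursor, stereocentres set one at a time by 1,2- or 1,3-induction, and the likelihood that making A1 costs the steps it saves.

**Alternative 2:** The cut is at C4–C5. [(Ph3P)CuH]6 (a monovalent copper hydride) would reduce the acrylate of dione A3 to a C4 copper enolate, which adds to one of the two ring carbonyls and gives hydroxy ester A4.
- Merits: C4 is made quaternary with C19 already at the ester level, so there is no separate C4 methylation. The C2 oxygen sits on the tether with its final configuration. The C9 ketone is left for the same end game. For C4 and C2 this road is as good as or better than the chosen one.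
- Weak points: C5 emerges as a tertiary alcohol and C6 has no oxygen, so dehydration toward C6 and a hydroboration are needed on a β-hydroxy ester prone to retro-aldol cleavage. Which carbonyl is attacked, and hence the C4/C10 relationship, is governed only by the C2 centre on the chain.
- Comparison: the chosen plan pays with the C2 inversion and the C4 sequence, but it has the C6 oxygen from its first stereocentre and sets H5 directly.

**Alternative 3:** The cut is at C1–C10. Heating methylene pyran A5 would break O–C6 and join C1 to C10 through a boat Claisen transition state, giving ketone A6.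
- Merits: the transfer of chirality from C6–O to the quaternary C10 is suprafacial and arguably more dependable than the enolate alkylation of the chosen plan. C4 is set beforehand. The C5=C6 alkene of A6 can be hydroborated from the α face to give H5α and the 6α-hydroxyl.
- Weak points: hydride reduction of the C2 ketone of A6 should give the axial 2β-alcohol, now flanked by two syn-axial groups, so the same inversion returns in a harder setting. A5 is an acid-sensitive exocyclic enol ether and needs the quaternary C4 centre and a defined C6 carbinol. The boat geometry calls for high temperature. The C6 oxygen is used for one bond and then has to be put back.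
- Comparison: the chosen plan keeps the C6 oxygen in the molecule, forms both ring-B-to-ring-A bonds in one flask from purchased reagents, and inverts C2 at its least hindered stage.

Key step: step 5

Convention: labdane numbering is used for all compounds, including the monocyclic ones (ring B = C5–C10); β is the face of the C10 methyl group.

Assumption: the lipase acetylates the (R)-enantiomer of 3 faster (the alkene side of the carbinol counting as the larger substituent), so that (S)-alcohol 4 is the recovered fraction.

Assumption: C9 of 10, C8 of 16–21, and C4 of 17 and 18 are drawn as the expected major epimers; all of these centres are cleared in later steps, so either epimer serves.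

## Route

Step 1
Reactants: 1 2-methylcyclohex-2-en-1-one
Product: 2 trimethyl[(2-methylcyclohexa-1,3-dien-1-yl)oxy]silane
Conditions: MeMgBr, FeCl3 (5 mol %), Et2O, −20 °C; then Me3SiCl, Et3N, DMPU, −20 °C → rt
Reagents that add atoms: chlorotrimethylsilane C[Si](C)(C)Cl
Why: Iron-catalysed deprotonation of the enone by the Grignard reagent takes the γ-hydrogen and gives the through-conjugated dienolate, which is silylated on oxygen; this is the known way to 1-silyloxy-1,3-dienes and avoids the cross-conjugated isomer that amide bases give.

Step 2
Reactants: 2 trimethyl[(2-methylcyclohexa-1,3-dien-1-yl)oxy]silane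
Product: 3 rac-4-hydroxy-2-methylcyclohex-2-en-1-one
Conditions: mCPBA, NaHCO3, CH2Cl2, −20 °C; then 1 M HCl, THF, 0 °C
Reagents that add atoms: 3-chloroperbenzoic acid OOC(=O)c1cccc(Cl)c1
Why: Vinylogous Rubottom oxidation: the peracid should attack the distal, unhindered C3=C4 bond of the dienol ether, and opening of the epoxide with loss of silicon gives the γ-hydroxy enone as a racemate.

Step 3
Reactants: 3 rac-4-hydroxy-2-methylcyclohex-2-en-1-one
Product: 4 (S)-4-hydroxy-2-methylcyclohex-2-en-1-one
Conditions: Burkholderia cepacia lipase (Amano lipase PS), vinyl acetate, MTBE, 30 °C, run to just past half conversion; chromatography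
Reagents that add atoms: none
Why: Lipase-catalysed kinetic resolution by irreversible transesterification; the (R)-alcohol is acetylated and the slower (S)-alcohol, whose carbinol carbon becomes C6 of the target, is recovered, and running past half conversion should raise its enantiomeric purity.

Step 4
Reactants: 4 (S)-4-hydroxy-2-methylcyclohex-2-en-1-one
Product: 5 (S)-4-[(tert-butyldimethylsilyl)oxy]-2-methylcyclohex-2-en-1-one
Conditions: TBSCl, imidazole, DMF, rt
Reagents that add atoms: tert-butyldimethylsilyl chloride CC(C)(C)[Si](C)(C)Cl
Why: Standard silylation of a secondary alcohol; the bulky silyl ether also serves as the control element of the next step.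

Step 5
Reactants: 5 (S)-4-[(tert-butyldimethylsilyl)oxy]-2-methylcyclohex-2-en-1-one; 6 isopropenylmagnesium bromide; 7 ethyl bromoacetate
Product: 9 ethyl 2-[(1S,2S,3S)-3-(tert-butyldimethylsilyloxy)-1-methyl-6-oxo-2-(prop-1-en-2-yl)cyclohexyl]acetate, via bromomagnesium enolate 8 (not isolated)
Conditions: 6 (2.4 equiv), CuBr·SMe2 (1.2 equiv), THF, −78 → −45 °C; then HMPA, 7 (4 equiv), −45 → 0 °C
Reagents that add atoms: none
Why: The homocuprate formed from 6 and CuBr·SMe2 (monovalent copper) binds the enone, transfers the isopropenyl group to the β-carbon C5 (bond C4–C5) and leaves the C9/C10 enolate 8; HMPA then loosens the enolate aggregate so that C10 displaces bromide from 7 in an SN2 alkylation (bond C10–C1). The closest known reaction type is the anti-selective conjugate addition of cuprates to 4-silyloxycyclohex-2-enones with alkylation of the resulting enolate in the same flask. No ring is closed. C5 is set by the C6 silyloxy group, which sits pseudoaxial in the reactive half-chair, so the cuprate enters the β-carbon on the opposite face and gives the 5,6-trans product. C10 is set by the new C5 substituent: A(1,2) strain against the enolate methyl keeps the isopropenyl group pseudoaxial, the electrophile approaches axially from the other face, and the acetate arm ends trans to C4. The step needs 1,4- over 1,2-addition (secured by copper), C- over O-alkylation and reaction at C10 before the enolate can equilibrate to C8 (a soft, reactive α-bromo ester in excess, polar cosolvent, low temperature), and the two anti inductions, which rest only on the carbinol centre of 5.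

Step 6
Reactants: 9 ethyl 2-[(1S,2S,3S)-3-(tert-butyldimethylsilyloxy)-1-methyl-6-oxo-2-(prop-1-en-2-yl)cyclohexyl]acetate
Product: 10 2-[(1S,2S,3S)-3-(tert-butyldimethylsilyloxy)-6-hydroxy-1-methyl-2-(prop-1-en-2-yl)cyclohexyl]ethan-1-ol (C9 hydroxyl equatorial, cis to the ring methyl)
Conditions: LiAlH4, THF, 0 °C
Reagents that add atoms: none
Why: Hydride reduction of both ester and ketone, because the ester cannot be taken to the aldehyde past the more electrophilic ketone; axial hydride delivery should give mainly the equatorial C9 alcohol, a temporary centre removed in step 7.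

Step 7
Reactants: 10 diol (C2 primary and C9 secondary hydroxyls)
Product: 11 2-[(1S,2S,3S)-3-(tert-butyldimethylsilyloxy)-1-methyl-6-oxo-2-(prop-1-en-2-yl)cyclohexyl]acetaldehyde
Conditions: Dess–Martin periodinane (2.5 equiv), NaHCO3, CH2Cl2, 0 °C → rt
Reagents that add atoms: none
Why: Dess–Martin oxidation of both alcohols under buffered, non-enolizing conditions, so that the 1,4-keto aldehyde is not exposed to aldol chemistry.

Step 8
Reactants: 11 keto aldehyde
Product: 12 6α-(tert-butyldimethylsilyloxy)-2β-hydroxy-10β-methyl-4-methylene-5α-decalin-9-one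
Conditions: Me2AlCl (2.5 equiv), CH2Cl2, −78 → −20 °C
Reagents that add atoms: none
Why: Lewis acid-promoted type-2 intramolecular carbonyl-ene reaction: C2 of the aldehyde bonds to the alkene terminus C3 while a hydrogen of the isopropenyl methyl passes to oxygen, closing ring A as a trans-decalin (both arms equatorial on ring B) with an exocyclic methylene at C4. The bicyclic transition state places the oxygen axial, cis-1,3 to the hydrogen donor, so the 2β-alcohol should form; the hindered C9 ketone is a much poorer enophile.

Step 9
Reactants: 12 2β-hydroxy decalone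
Product: 13 6α-(tert-butyldimethylsilyloxy)-10β-methyl-4-methylene-2α-(4-nitrobenzoyloxy)-5α-decalin-9-one
Conditions: 4-nitrobenzoic acid, PPh3, DIAD, toluene, 0 °C → rt
Reagents that add atoms: 4-nitrobenzoic acid OC(=O)c1ccc(cc1)[N+](=O)[O-]
Why: Mitsunobu inversion: the axial oxyphosphonium group is displaced from the open α face with inversion to give the equatorial 2α-ester; the acidic nitrobenzoic acid is the usual partner for hindered secondary alcohols, and C4 is still trigonal, so only the C10 methyl flanks the reacting centre.

Step 10
Reactants: 13 2α-(4-nitrobenzoate)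
Product: 14 6α-(tert-butyldimethylsilyloxy)-2α-hydroxy-10β-methyl-4-methylene-5α-decalin-9-one
Conditions: K2CO3, MeOH, rt
Reagents that add atoms: none
Why: Base-catalysed transesterification of an activated aryl ester; the silyl ether and the ketone are not affected.

Step 11
Reactants: 14 2α-hydroxy decalone
Product: 15 2α,6α-bis(tert-butyldimethylsilyloxy)-10β-methyl-4-methylene-5α-decalin-9-one
Conditions: TBSCl, imidazole, DMF, 40 °C
Reagents that add atoms: tert-butyldimethylsilyl chloride CC(C)(C)[Si](C)(C)Cl
Why: Silylation of the now equatorial secondary alcohol, so that it survives the enolate steps and leaves with the other silyl ethers at the end.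

Step 12
Reactants: 15 bis-silyl ether ketone
Product: 16 2α,6α-bis(tert-butyldimethylsilyloxy)-8α,10β-dimethyl-4-methylene-5α-decalin-9-one
Conditions: LiN(iPr)2, THF, −78 °C; MeI, −78 → −30 °C
Reagents that add atoms: iodomethane CI
Why: Kinetic enolate alkylation; C8 is the only enolizable position because C10 is quaternary, and the methyl should enter anti to the C10 methyl to sit equatorial. The centre is cleared in step 18.

Step 13
Reactants: 16 8-methyl ketone
Product: 17 spiro-epoxide of 16 at C4 (oxygen α; 4,19-epoxy-2α,6α-bis(tert-butyldimethylsilyloxy)-8α,10β-dimethyl-5α-decalin-9-one)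
Conditions: mCPBA, NaHCO3, CH2Cl2, 0 °C
Reagents that add atoms: 3-chloroperbenzoic acid OOC(=O)c1cccc(Cl)c1
Why: Prilezhaev epoxidation of the only alkene, expected from the face away from the C10 methyl; a 1,1-disubstituted alkene reacts far faster than the hindered ketone undergoes Baeyer–Villiger oxidation.

Step 14
Reactants: 17 spiro-epoxide
Product: 18 2α,6α-bis(tert-butyldimethylsilyloxy)-4α-formyl-8α,10β-dimethyl-5α-decalin-9-one (C4–H β)
Conditions: BF3·OEt2, CH2Cl2, −78 °C
Reagents that add atoms: none
Why: Meinwald rearrangement: ionisation at the tertiary C4 and a 1,2-hydride shift from the epoxide methylene give the aldehyde, whose carbon is C19; the C4 configuration is erased in the next step.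

Step 15
Reactants: 18 C4 aldehyde
Product: 19 2α,6α-bis(tert-butyldimethylsilyloxy)-4β-formyl-4α,8α,10β-trimethyl-5α-decalin-9-one
Conditions: KOtBu (1.3 equiv), THF/tBuOH, 0 °C; MeI
Reagents that add atoms: iodomethane CI
Why: α-Methylation of an α-branched aldehyde through its potassium enolate; the C10 methyl blocks the β face in a 1,3-diaxial sense, so the methyl enters from the α face and the formyl group ends axial as C19. The aldehyde is more acidic than the ketone, whose only α-hydrogen is tertiary and flanked on both sides.

Step 16
Reactants: 19 quaternary aldehyde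
Product: 20 2α,6α-bis(tert-butyldimethylsilyloxy)-4β-(hydroxymethyl)-4α,8α,10β-trimethyl-5α-decalin-9-one
Conditions: NaBH4, MeOH/THF, −20 → 0 °C
Reagents that add atoms: none
Why: Chemoselective borohydride reduction of the aldehyde; the ketone between a quaternary and a tertiary carbon should react much more slowly at this temperature.

Step 17
Reactants: 20 primary alcohol
Product: 21 2α,6α-bis(tert-butyldimethylsilyloxy)-4β-[(tert-butyldimethylsilyloxy)methyl]-4α,8α,10β-trimethyl-5α-decalin-9-one
Conditions: TBSCl, imidazole, DMF, rt
Reagents that add atoms: tert-butyldimethylsilyl chloride CC(C)(C)[Si](C)(C)Cl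
Why: Silylation of the primary alcohol, which would otherwise be sulfonylated in step 18.

Step 18
Reactants: 21 tris-silyl ether ketone
Product: 22 C8=C9 enol triflate (2α,6α,19-tris(tert-butyldimethylsilyloxy)-9-(trifluoromethanesulfonyloxy)-podocarp-8-ene-type decalin with C17 methyl on C8)
Conditions: KN(SiMe3)2, THF, −78 → 0 °C; PhNTf2, −78 °C → rt
Reagents that add atoms: N-phenylbis(trifluoromethanesulfonimide) O=S(=O)(N(c1ccccc1)S(=O)(=O)C(F)(F)F)C(F)(F)F
Why: Enolate O-sulfonylation; the only α-hydrogen is on C8, so the tetrasubstituted C8=C9 enol triflate forms regiospecifically, as with other 2,2,6-trisubstituted cyclohexanones.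

Step 19
Reactants: 22 enol triflate
Product: 23 2α,6α,19-tris(tert-butyldimethylsilyloxy)-9-vinyl diene (C8=C9 and C11=C12)
Conditions: CH2=CHMgBr, ZnCl2, THF, 0 °C; then 22, Pd(PPh3)4 (5 mol %, zerovalent palladium), THF, 50 °C
Reagents that add atoms: vinylmagnesium bromide C=C[Mg]Br
Why: Negishi coupling of an alkenyl triflate with a small, reactive alkenylzinc reagent; oxidative addition of zerovalent palladium into the C–OTf bond, transmetalation and reductive elimination form C9–C11 without base.

Step 20
Reactants: 23 diene; 24 4-bromofuran-2(5H)-one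
Product: 26 2α,6α,19-tris(tert-butyldimethylsilyloxy)labda-8,13-dien-15,16-olide, via alkylborane 25 (not isolated)
Conditions: 9-BBN, THF, 0 °C → rt; then 24, Pd(dppf)Cl2 (5 mol %, divalent palladium precatalyst), AsPh3, K3PO4, DMF/H2O, rt → 40 °C
Reagents that add atoms: none
Why: 9-BBN adds only to the monosubstituted alkene, boron going to the terminal C12, and leaves the tetrasubstituted alkene; B-alkyl Suzuki–Miyaura coupling with the vinylogous acyl bromide then forms C12–C13 under a phosphate base mild enough for the butenolide.

Step 21
Reactants: 26 tris-silyl ether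
Product: 27 2α,6α,19-trihydroxylabda-8,13-dien-15,16-olide (target, CNP0387838.1)
Conditions: HF·pyridine, pyridine/THF, 0 °C → rt
Reagents that add atoms: none
Why: Fluoride cleavage of all three silyl ethers under buffered, non-basic conditions that the butenolide and the tetrasubstituted alkene tolerate; no stereocentre is touched.

## Compound list

1 | 2-methylcyclohex-2-en-1-one | CC1=CCCCC1=O | starting material
2 | trimethyl[(2-methylcyclohexa-1,3-dien-1-yl)oxy]silane | CC1=C(O[Si](C)(C)C)CCC=C1 | intermediate
3 | rac-4-hydroxy-2-methylcyclohex-2-en-1-one | CC1=CC(O)CCC1=O | intermediate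
4 | (S)-4-hydroxy-2-methylcyclohex-2-en-1-one | CC1=C[C@@H](O)CCC1=O | intermediate
5 | (S)-4-[(tert-butyldimethylsilyl)oxy]-2-methylcyclohex-2-en-1-one | CC1=C[C@@H](O[Si](C)(C)C(C)(C)C)CCC1=O | intermediate
6 | isopropenylmagnesium bromide (commercial THF solution) | CC(=C)[Mg]Br | starting material
7 | ethyl bromoacetate | CCOC(=O)CBr | starting material
8 | bromomagnesium C9 enolate of the conjugate adduct (C5 isopropenyl trans to C6 silyloxy; not isolated) | Br[Mg]OC1=C(C)[C@H](C(C)=C)[C@@H](O[Si](C)(C)C(C)(C)C)CC1 | intermediate
9 | ethyl 2-[(1S,2S,3S)-3-(tert-butyldimethylsilyloxy)-1-methyl-6-oxo-2-(prop-1-en-2-yl)cyclohexyl]acetate | O=C1[C@@](C)(CC(=O)OCC)[C@H](C(C)=C)[C@@H](O[Si](C)(C)C(C)(C)C)CC1 | intermediate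
10 | 2-[(1S,2S,3S)-3-(tert-butyldimethylsilyloxy)-6-hydroxy-1-methyl-2-(prop-1-en-2-yl)cyclohexyl]ethan-1-ol (C9 hydroxyl cis to the ring methyl) | O[C@@H]1[C@@](C)(CCO)[C@H](C(C)=C)[C@@H](O[Si](C)(C)C(C)(C)C)CC1 | intermediate
11 | 2-[(1S,2S,3S)-3-(tert-butyldimethylsilyloxy)-1-methyl-6-oxo-2-(prop-1-en-2-yl)cyclohexyl]acetaldehyde | O=C1[C@@](C)(CC=O)[C@H](C(C)=C)[C@@H](O[Si](C)(C)C(C)(C)C)CC1 | intermediate
12 | 6α-(tert-butyldimethylsilyloxy)-2β-hydroxy-10β-methyl-4-methylene-5α-decalin-9-one | O=C1[C@@]2(C)C[C@H](O)CC(=C)[C@@H]2[C@@H](O[Si](C)(C)C(C)(C)C)CC1 | intermediate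
13 | 2α-(4-nitrobenzoate) of the C2 epimer of 12 | O=C1[C@@]2(C)C[C@@H](OC(=O)c3ccc(cc3)[N+](=O)[O-])CC(=C)[C@@H]2[C@@H](O[Si](C)(C)C(C)(C)C)CC1 | intermediate
14 | 6α-(tert-butyldimethylsilyloxy)-2α-hydroxy-10β-methyl-4-methylene-5α-decalin-9-one | O=C1[C@@]2(C)C[C@@H](O)CC(=C)[C@@H]2[C@@H](O[Si](C)(C)C(C)(C)C)CC1 | intermediate
15 | 2α,6α-bis(tert-butyldimethylsilyloxy)-10β-methyl-4-methylene-5α-decalin-9-one | O=C1[C@@]2(C)C[C@@H](O[Si](C)(C)C(C)(C)C)CC(=C)[C@@H]2[C@@H](O[Si](C)(C)C(C)(C)C)CC1 | intermediate
16 | 2α,6α-bis(tert-butyldimethylsilyloxy)-8α,10β-dimethyl-4-methylene-5α-decalin-9-one | O=C1[C@@]2(C)C[C@@H](O[Si](C)(C)C(C)(C)C)CC(=C)[C@@H]2[C@@H](O[Si](C)(C)C(C)(C)C)C[C@H]1C | intermediate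
17 | C4 spiro-epoxide of 16 (oxygen α) | O=C1[C@@]2(C)C[C@@H](O[Si](C)(C)C(C)(C)C)C[C@]3(CO3)[C@@H]2[C@@H](O[Si](C)(C)C(C)(C)C)C[C@H]1C | intermediate
18 | 2α,6α-bis(tert-butyldimethylsilyloxy)-4α-formyl-8α,10β-dimethyl-5α-decalin-9-one | O=C1[C@@]2(C)C[C@@H](O[Si](C)(C)C(C)(C)C)C[C@@H](C=O)[C@@H]2[C@@H](O[Si](C)(C)C(C)(C)C)C[C@H]1C | intermediate
19 | 2α,6α-bis(tert-butyldimethylsilyloxy)-4β-formyl-4α,8α,10β-trimethyl-5α-decalin-9-one | O=C1[C@@]2(C)C[C@@H](O[Si](C)(C)C(C)(C)C)C[C@](C)(C=O)[C@@H]2[C@@H](O[Si](C)(C)C(C)(C)C)C[C@H]1C | intermediate
20 | 2α,6α-bis(tert-butyldimethylsilyloxy)-4β-(hydroxymethyl)-4α,8α,10β-trimethyl-5α-decalin-9-one | O=C1[C@@]2(C)C[C@@H](O[Si](C)(C)C(C)(C)C)C[C@](C)(CO)[C@@H]2[C@@H](O[Si](C)(C)C(C)(C)C)C[C@H]1C | intermediate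
21 | 2α,6α-bis(tert-butyldimethylsilyloxy)-4β-[(tert-butyldimethylsilyloxy)methyl]-4α,8α,10β-trimethyl-5α-decalin-9-one | O=C1[C@@]2(C)C[C@@H](O[Si](C)(C)C(C)(C)C)C[C@](C)(CO[Si](C)(C)C(C)(C)C)[C@@H]2[C@@H](O[Si](C)(C)C(C)(C)C)C[C@H]1C | intermediate
22 | C8=C9 enol triflate of 21 | CC1=C(OS(=O)(=O)C(F)(F)F)[C@@]2(C)C[C@@H](O[Si](C)(C)C(C)(C)C)C[C@](C)(CO[Si](C)(C)C(C)(C)C)[C@@H]2[C@@H](O[Si](C)(C)C(C)(C)C)C1 | intermediate
23 | 9-vinyl diene (C8=C9, C11=C12), tris-silyl ether | CC1=C(C=C)[C@@]2(C)C[C@@H](O[Si](C)(C)C(C)(C)C)C[C@](C)(CO[Si](C)(C)C(C)(C)C)[C@@H]2[C@@H](O[Si](C)(C)C(C)(C)C)C1 | intermediate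
24 | 4-bromofuran-2(5H)-one | O=C1C=C(Br)CO1 | starting material
25 | C12 B-alkyl-9-borabicyclo[3.3.1]nonane from 23 (not isolated) | CC1=C(CCB3C4CCCC3CCC4)[C@@]2(C)C[C@@H](O[Si](C)(C)C(C)(C)C)C[C@](C)(CO[Si](C)(C)C(C)(C)C)[C@@H]2[C@@H](O[Si](C)(C)C(C)(C)C)C1 | intermediate
26 | 2α,6α,19-tris(tert-butyldimethylsilyloxy)labda-8,13-dien-15,16-olide | CC1=C(CCC3=CC(=O)OC3)[C@@]2(C)C[C@@H](O[Si](C)(C)C(C)(C)C)C[C@](C)(CO[Si](C)(C)C(C)(C)C)[C@@H]2[C@@H](O[Si](C)(C)C(C)(C)C)C1 | intermediate
27 | 2α,6α,19-trihydroxylabda-8,13-dien-15,16-olide, (2R,4S,5R,6S,10S) | CC1=C(CCC2=CC(=O)OC2)[C@@]2(C)C[C@@H](O)C[C@](C)(CO)[C@@H]2[C@@H](O)C1 | target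

## Step count and least certain steps

Total: 21 steps. Longest linear sequence: 21 steps (1 → 27); 6, 7 and 24 are purchased.

**Step 5 (key step).** The most likely failure is slow C-alkylation of the hindered, copper-bound tetrasubstituted enolate, so that proton transfer toward C8 or plain protonation on work-up competes; erosion of the anti selectivity of the alkylation is the second concern. Fallback, from 5 to 9: the cuprate addition is run in the presence of Me3SiCl and the trimethylsilyl enol ether F1 is isolated. MeLi in THF then releases the lithium enolate F2 free of copper salts, and this is alkylated with 7 in THF/HMPA to give 9.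

**Step 9.** The most likely failure is E2 elimination of the axial oxyphosphonium ion toward the allylic C3 hydrogens outrunning substitution, or sluggish activation next to the C10 methyl. Fallback, from 12 to 14 (step 10 is then not needed): Tf2O and pyridine give the 2β-triflate F3. Bu4NNO2 in DMF at rt displaces it with inversion (Lattrell–Dax reaction) to the 2α-nitrite ester F4, which hydrolyses to 14 on aqueous work-up.

**Step 8.** The most likely failure is that the clash between the axial oxygen and the C10 methyl in the concerted transition state diverts the reaction to a stepwise Prins path (chloride capture, proton loss into the ring) or erodes the selectivity at C2. Any 2α-alcohol formed is already 14. Fallback, from 5 to 14 (steps 9 and 10 are then not needed): the ene closure is replaced by a Hosomi–Sakurai closure. The key step is run with the cuprate from the Grignard reagent of 2-bromo-3-(trimethylsilyl)propene and 7 to give allylsilane keto ester F5. LiAlH4 gives diol F6 and Dess–Martin periodinane gives keto aldehyde F7. BF3·OEt2 at −78 °C then closes ring A through an open transition state that has no need for an axial oxygen and should give 14.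

**Step 2 (with the dienol ether of step 1).** The most likely failure is loss of regiocontrol: deprotonation at C6 to the cross-conjugated ether, or peracid attack on the enol ether double bond leading to hydroxylation at C2. Fallback, from 1 to 3: KOtBu followed by kinetic protonation with AcOH gives the deconjugated ketone 2-methylcyclohex-3-en-1-one F8. mCPBA gives the epoxy ketone F9, and Et3N opens the epoxide by β-elimination to 3.

**Step 3.** The most likely failure is insufficient discrimination of the enantiomers by the lipase, because the two ring arms at the carbinol differ little in size, or a reversed sense. Fallback, from 3 to 4: esterification of 3 with (S)-2-methoxy-2-phenylacetic acid (DCC, DMAP, −10 °C) gives the diastereomeric esters F10 (from the (S)-alcohol) and F11 (from the (R)-alcohol). These are separated by chromatography or crystallisation, and K2CO3 in MeOH releases 4 from F10.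

**Step 20.** The most likely failure is decomposition of bromobutenolide 24 or protodeboronation of 25 under the aqueous base before transmetalation. Fallback, from 23 to 26: hydroboration as before, then oxidative work-up with NaBO3·4H2O, gives the C12 alcohol F12. I2, PPh3 and imidazole give iodide F13. Zinc insertion (Zn dust, LiCl, THF) gives the alkylzinc iodide F14, which is coupled with 24 under base-free Negishi conditions (Pd(PPh3)4, THF, rt) to give 26.

## Further compounds

F1 | step 5 | trimethylsilyl enol ether of the conjugate adduct | C[Si](C)(C)OC1=C(C)[C@H](C(C)=C)[C@@H](O[Si](C)(C)C(C)(C)C)CC1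
F2 | step 5 | lithium enolate of the conjugate adduct | [Li]OC1=C(C)[C@H](C(C)=C)[C@@H](O[Si](C)(C)C(C)(C)C)CC1
F3 | step 9 | 2β-triflate of 12 | O=C1[C@@]2(C)C[C@H](OS(=O)(=O)C(F)(F)F)CC(=C)[C@@H]2[C@@H](O[Si](C)(C)C(C)(C)C)CC1
F4 | step 9 | 2α-nitrite ester of 14 | O=C1[C@@]2(C)C[C@@H](ON=O)CC(=C)[C@@H]2[C@@H](O[Si](C)(C)C(C)(C)C)CC1
F5 | step 8 | ethyl 2-[(1S,2R,3S)-3-(tert-butyldimethylsilyloxy)-1-methyl-6-oxo-2-[3-(trimethylsilyl)prop-1-en-2-yl]cyclohexyl]acetate | O=C1[C@@](C)(CC(=O)OCC)[C@H](C(=C)C[Si](C)(C)C)[C@@H](O[Si](C)(C)C(C)(C)C)CC1
F6 | step 8 | allylsilane diol (C9 hydroxyl cis to the ring methyl) | O[C@@H]1[C@@](C)(CCO)[C@H](C(=C)C[Si](C)(C)C)[C@@H](O[Si](C)(C)C(C)(C)C)CC1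
F7 | step 8 | allylsilane keto aldehyde | O=C1[C@@](C)(CC=O)[C@H](C(=C)C[Si](C)(C)C)[C@@H](O[Si](C)(C)C(C)(C)C)CC1
F8 | step 2 | 2-methylcyclohex-3-en-1-one (racemic) | CC1C=CCCC1=O
F9 | step 2 | 3,4-epoxy-2-methylcyclohexan-1-one (racemic, both epoxide faces) | CC1C2OC2CCC1=O
F10 | step 3 | (S)-2-methyl-1-oxocyclohex-2-en-4-yl (S)-2-methoxy-2-phenylacetate | CC1=C[C@@H](OC(=O)[C@@H](OC)c2ccccc2)CCC1=O
F11 | step 3 | (R)-2-methyl-1-oxocyclohex-2-en-4-yl (S)-2-methoxy-2-phenylacetate | CC1=C[C@H](OC(=O)[C@@H](OC)c2ccccc2)CCC1=O
F12 | step 20 | C12 primary alcohol from 23 | CC1=C(CCO)[C@@]2(C)C[C@@H](O[Si](C)(C)C(C)(C)C)C[C@](C)(CO[Si](C)(C)C(C)(C)C)[C@@H]2[C@@H](O[Si](C)(C)C(C)(C)C)C1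
F13 | step 20 | C12 iodide | CC1=C(CCI)[C@@]2(C)C[C@@H](O[Si](C)(C)C(C)(C)C)C[C@](C)(CO[Si](C)(C)C(C)(C)C)[C@@H]2[C@@H](O[Si](C)(C)C(C)(C)C)C1
F14 | step 20 | C12 alkylzinc iodide | CC1=C(CC[Zn]I)[C@@]2(C)C[C@@H](O[Si](C)(C)C(C)(C)C)C[C@](C)(CO[Si](C)(C)C(C)(C)C)[C@@H]2[C@@H](O[Si](C)(C)C(C)(C)C)C1
A1 | alternative 1 | acyclic triene with (E)-aryl enol ether | C=C(C)/C(CCOC(=O)C(C)(C)C)=C(C)/C[C@@H](O[Si](C)(C)C(C)(C)C)C[C@](C)(CO[Si](C)(C)C(C)(C)C)/C=C/Oc1ccc(OC)cc1
A2 | alternative 1 | decalin cycloadduct with C6 aryl ether | CC1=C(CCOC(=O)C(C)(C)C)[C@@]2(C)C[C@@H](O[Si](C)(C)C(C)(C)C)C[C@](C)(CO[Si](C)(C)C(C)(C)C)[C@@H]2[C@@H](Oc3ccc(OC)cc3)C1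
A3 | alternative 2 | 2-methylcyclohexane-1,3-dione with acrylate side chain | O=C1CCCC(=O)C1(C)C[C@@H](O[Si](C)(C)C(C)(C)C)CC(=C)C(=O)OC
A4 | alternative 2 | bicyclic β-hydroxy ester with C9 ketone | O=C1[C@@]2(C)C[C@@H](O[Si](C)(C)C(C)(C)C)C[C@](C)(C(=O)OC)[C@@]2(O)CCC1
A5 | alternative 3 | 2-methylene pyran fused to ring B at C5–C6 | C=C1C[C@](C)(CO[Si](C)(C)C(C)(C)C)C2=C(C)C(OCc3ccc(OC)cc3)CC[C@@H]2O1
A6 | alternative 3 | 2-oxo decalin with C5=C6 alkene | O=C1C[C@](C)(CO[Si](C)(C)C(C)(C)C)C2=CCCC(OCc3ccc(OC)cc3)[C@@]2(C)C1
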